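The route is built on the C5–C6 bond: C6, the γ-carbon of the butenolide ring, carries C5 of the C4–C5 oxirane inside the ten-membered carbocycle, which is a vinylogous aldol retron once C4 bears chloride. In one operation a 2-silyloxyfuran adds through C6 to a tertiary α-chloro aldehyde, closing the carbocycle and restoring the C7=C11 butenolide, and the C5 alkoxide then displaces chloride to close the epoxide; C5 and C6 are set. The precursor is the open C1–C10 chain with C1 masked as a dithiane, the (S)-chloride and aldehyde at C4/C5, silyl ethers at C8, C9 and C13, and the silyloxyfuran at C7.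

Key step: step 24

Remark: atoms carry the numbers of the target's carbocycle and lactone (C1 ketone, C4/C5 epoxide, C6 lactone O–CH, C7=C11, C8 ester carbinol, C9 carbinol, C10 C-methyl, C12 lactone C=O, C13 CH2O). TBS = tert-butyldimethylsilyl, TES = triethylsilyl, TIPS = triisopropylsilyl. Silyl ethers 1 and 9 are assumed to be purchasable.

Step 1
Reactants: 1 tert-butyl(but-3-yn-1-yloxy)dimethylsilane
Product: 3 (E)-5-(tert-butyldimethylsilyloxy)-3-methylpent-2-en-1-ol, via alkenylalane 2 (not isolated)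
Conditions: AlMe3, Cp2ZrCl2 (cat.), CH2Cl2, 0 °C to rt; then n-BuLi, (CH2O)n, THF, −78 °C to rt
Reagents that add atoms: trimethylaluminium C[Al](C)C; formaldehyde (as paraformaldehyde) C=O
Why: Zirconium-catalysed Negishi carboalumination adds methyl and aluminium syn across the terminal alkyne with aluminium on the terminal carbon, and the alanate formed with n-BuLi is hydroxymethylated with retention, so only the E-trisubstituted allylic alcohol should form.

Step 2
Reactants: 3 (E)-5-(tert-butyldimethylsilyloxy)-3-methylpent-2-en-1-ol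
Product: 4 [(2R,3R)-3-[2-(tert-butyldimethylsilyloxy)ethyl]-3-methyloxiran-2-yl]methanol
Conditions: Ti(OiPr)4 (cat.), D-(−)-diethyl tartrate (cat.), t-BuOOH, 4 Å MS, CH2Cl2, −20 °C
Reagents that add atoms: tert-butyl hydroperoxide CC(C)(C)OO
Why: Sharpless asymmetric epoxidation of an E-trisubstituted allylic alcohol is a very reliable case, and the D-(−)-tartrate directs oxygen to the face that gives the (2R,3R)-epoxide, i.e. R at the future C4.

Step 3
Reactants: 4 [(2R,3R)-3-[2-(tert-butyldimethylsilyloxy)ethyl]-3-methyloxiran-2-yl]methanol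
Product: 5 (2R,3S)-5-(tert-butyldimethylsilyloxy)-3-chloro-3-methylpentane-1,2-diol
Conditions: ClTi(OiPr)3, CH2Cl2, 0 °C to rt
Reagents that add atoms: chlorotitanium triisopropoxide CC(C)O[Ti](Cl)(OC(C)C)OC(C)C
Why: Titanium-assisted nucleophilic opening of a 2,3-epoxy alcohol: the bound titanium alkoxide activates the oxirane and chloride enters at the tertiary C3 carbon (future C4) from the rear, so C–O is replaced by C–Cl with inversion to the (S)-chloride while the secondary carbinol is untouched.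

Step 4
Reactants: 5 (2R,3S)-5-(tert-butyldimethylsilyloxy)-3-chloro-3-methylpentane-1,2-diol
Product: 6 (4R)-4-[(2S)-4-(tert-butyldimethylsilyloxy)-2-chlorobutan-2-yl]-2,2-dimethyl-1,3-dioxolane
Conditions: 2,2-dimethoxypropane, PPTS (cat.), CH2Cl2, rt
Reagents that add atoms: 2,2-dimethoxypropane COC(C)(C)OC
Why: Acid-catalysed transketalisation ties the 1,2-diol up as the five-membered acetonide, which keeps the chlorohydrin from closing under the basic steps that follow.

Step 5
Reactants: 6 (4R)-4-[(2S)-4-(tert-butyldimethylsilyloxy)-2-chlorobutan-2-yl]-2,2-dimethyl-1,3-dioxolane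
Product: 7 (3S)-3-chloro-3-[(4R)-2,2-dimethyl-1,3-dioxolan-4-yl]butan-1-ol
Conditions: TBAF, AcOH, THF, 0 °C to rt
Reagents that add atoms: none
Why: Fluoride desilylation buffered with acetic acid frees the primary alcohol without leaving a basic alkoxide near the tertiary chloride.

Step 6
Reactants: 7 (3S)-3-chloro-3-[(4R)-2,2-dimethyl-1,3-dioxolan-4-yl]butan-1-ol
Product: 8 (4R)-4-[(2S)-2-chloro-4-iodobutan-2-yl]-2,2-dimethyl-1,3-dioxolane
Conditions: I2, PPh3, imidazole, CH2Cl2, 0 °C
Reagents that add atoms: iodine [I][I]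
Why: Appel-type iodination (PPh3/I2/imidazole) turns the primary alcohol into the primary iodide under neutral conditions that leave acetonide and tertiary chloride alone.

Step 7
Reactants: 9 (tert-butyldimethylsilyloxy)acetaldehyde
Product: 11 (2R,3R)-1-(tert-butyldimethylsilyloxy)-3-methylpent-4-en-2-ol, via borinate ester 10 (not isolated)
Conditions: (E)-but-2-ene, KOtBu, n-BuLi, THF, −78 to −45 °C; (+)-Ipc2BOMe, −78 °C; BF3·OEt2; 9, −78 °C; then NaOH, H2O2
Reagents that add atoms: (E)-but-2-ene C/C=C/C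
Why: Brown asymmetric crotylboration: the (E)-crotylborane reacts through a closed chair (Zimmerman–Traxler) transition state that gives the anti C9/C10 relationship, and the isopinocampheyl groups derived from (+)-Ipc2BOMe select the aldehyde face that leads to the 2R,3R alcohol.

Step 8
Reactants: 11 (2R,3R)-1-(tert-butyldimethylsilyloxy)-3-methylpent-4-en-2-ol
Product: 12 (2R,3R)-1,2-bis(tert-butyldimethylsilyloxy)-3-methylpent-4-ene
Conditions: TBSCl, imidazole, DMF, rt
Reagents that add atoms: tert-butyldimethylsilyl chloride CC(C)(C)[Si](C)(C)Cl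
Why: Standard silylation of the secondary alcohol; the C9 silyl ether later acts as the non-chelating polar group that steers the C8 reduction.

Step 9
Reactants: 12 (2R,3R)-1,2-bis(tert-butyldimethylsilyloxy)-3-methylpent-4-ene
Product: 14 (2S,3R)-3,4-bis(tert-butyldimethylsilyloxy)-2-methylbutanal, via secondary ozonide 13 (not isolated)
Conditions: O3, CH2Cl2, −78 °C; then PPh3, −78 °C to rt
Reagents that add atoms: ozone [O-][O+]=O
Why: Ozonolysis with reductive work-up cuts the vinyl group to the C1 aldehyde at low temperature without touching the α-stereocentre, and the aldehyde is used crude.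

Step 10
Reactants: 14 (2S,3R)-3,4-bis(tert-butyldimethylsilyloxy)-2-methylbutanal; 15 propane-1,3-dithiol
Product: 16 2-[(2S,3R)-3,4-bis(tert-butyldimethylsilyloxy)butan-2-yl]-1,3-dithiane
Conditions: MgBr2·OEt2, Et2O, 0 °C to rt
Reagents that add atoms: none
Why: Thioacetalisation under the mild Lewis acid MgBr2·OEt2 gives the 1,3-dithiane without epimerising the α-methyl centre or cleaving the silyl ethers.

Step 11
Reactants: 16 2-[(2S,3R)-3,4-bis(tert-butyldimethylsilyloxy)butan-2-yl]-1,3-dithiane; 8 (4R)-4-[(2S)-2-chloro-4-iodobutan-2-yl]-2,2-dimethyl-1,3-dioxolane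
Product: 18 2-[(2S,3R)-3,4-bis(tert-butyldimethylsilyloxy)butan-2-yl]-2-[(3S)-3-chloro-3-[(4R)-2,2-dimethyl-1,3-dioxolan-4-yl]butyl]-1,3-dithiane, via 2-lithiodithiane 17 (not isolated)
Conditions: t-BuLi, THF/HMPA, −78 °C; then 8, −78 °C
Reagents that add atoms: none
Why: Corey–Seebach umpolung: the 2-lithio-1,3-dithiane, formed quickly with t-BuLi in THF/HMPA, alkylates the primary iodide by SN2 at −78 °C, where the hindered tertiary chloride is expected to survive; this forms the C1–C2 bond.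

Step 12
Reactants: 18 the bis-TBS dithiane from step 11
Product: 19 (2R,3S)-2-(tert-butyldimethylsilyloxy)-3-[2-[(3S)-3-chloro-3-[(4R)-2,2-dimethyl-1,3-dioxolan-4-yl]butyl]-1,3-dithian-2-yl]butan-1-ol
Conditions: HF·pyridine, pyridine, THF, 0 °C
Reagents that add atoms: none
Why: Buffered HF·pyridine removes the unhindered primary silyl ether much faster than the flanked secondary one, and acetonide and dithiane do not react.

Step 13
Reactants: 19 the C8 primary alcohol from step 12
Product: 20 (2R,3S)-2-(tert-butyldimethylsilyloxy)-3-[2-[(3S)-3-chloro-3-[(4R)-2,2-dimethyl-1,3-dioxolan-4-yl]butyl]-1,3-dithian-2-yl]butanal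
Conditions: SO3·pyridine, DMSO, iPr2NEt, CH2Cl2, 0 °C
Reagents that add atoms: none
Why: Parikh–Doering oxidation tolerates the dithiane sulfur and gives the α-silyloxy aldehyde, which is used at once so that C9 cannot epimerise.

Step 14
Reactants: 21 but-2-yne-1,4-diol
Product: 22 4-(tert-butyldimethylsilyloxy)but-2-yn-1-ol
Conditions: NaH, THF, 0 °C; TBSCl (diol in excess)
Reagents that add atoms: tert-butyldimethylsilyl chloride CC(C)(C)[Si](C)(C)Cl
Why: Monosilylation of the symmetrical diol through its monosodium alkoxide, with the diol in excess, gives the mono-TBS ether.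

Step 15
Reactants: 22 4-(tert-butyldimethylsilyloxy)but-2-yn-1-ol
Product: 23 4-(tert-butyldimethylsilyloxy)but-2-yn-1-yl methyl carbonate
Conditions: ClCO2Me, pyridine, CH2Cl2, 0 °C
Reagents that add atoms: methyl chloroformate COC(=O)Cl
Why: Acylation of the propargylic alcohol gives the carbonate that serves as the leaving group in the carbonylation.

Step 16
Reactants: 23 4-(tert-butyldimethylsilyloxy)but-2-yn-1-yl methyl carbonate
Product: 24 methyl 2-[(tert-butyldimethylsilyloxy)methyl]buta-2,3-dienoate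
Conditions: Pd(OAc)2 (cat.), PPh3, CO (10 atm), MeOH, 45 °C
Reagents that add atoms: carbon monoxide [C-]#[O+]; methanol CO
Why: Tsuji-type carbonylation of a propargylic carbonate: zerovalent palladium attacks in an SN2' sense with loss of CO2 to give an allenylpalladium species, which inserts CO and is methanolysed to the 2,3-dienoate.

Step 17
Reactants: 24 methyl 2-[(tert-butyldimethylsilyloxy)methyl]buta-2,3-dienoate
Product: 25 3-[(tert-butyldimethylsilyloxy)methyl]-4-iodofuran-2(5H)-one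
Conditions: I2, NaHCO3, MeCN/H2O, rt
Reagents that add atoms: iodine [I][I]; water O
Why: Iodolactonisation of a 2,3-allenoate: iodine activates the central allene carbon, the ester carbonyl oxygen closes onto the terminal CH2 and the methyl group leaves as methanol, giving the 4-iodobutenolide that holds C6, C7, C11, C12 and C13.

Step 18
Reactants: 20 the C8 aldehyde from step 13; 25 3-[(tert-butyldimethylsilyloxy)methyl]-4-iodofuran-2(5H)-one
Product: 27 4-[(2R,3S)-2-(tert-butyldimethylsilyloxy)-3-[2-[(3S)-3-chloro-3-[(4R)-2,2-dimethyl-1,3-dioxolan-4-yl]butyl]-1,3-dithian-2-yl]-1-hydroxybutyl]-3-[(tert-butyldimethylsilyloxy)methyl]furan-2(5H)-one (both C8 epimers), via alkenylchromium dichloride 26 (not isolated)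
Conditions: CrCl2, NiCl2 (cat.), DMSO, rt
Reagents that add atoms: none
Why: Nozaki–Hiyama–Kishi coupling: zerovalent nickel inserts into the electron-poor alkenyl iodide, transmetallation gives an alkenyl species of trivalent chromium that adds only to the aldehyde and tolerates lactone, dithiane and tertiary chloride; C8 is left uncontrolled because the next step removes it.

Step 19
Reactants: 27 the C8 carbinol mixture from step 18
Product: 28 4-[(2R,3S)-2-(tert-butyldimethylsilyloxy)-3-[2-[(3S)-3-chloro-3-[(4R)-2,2-dimethyl-1,3-dioxolan-4-yl]butyl]-1,3-dithian-2-yl]butanoyl]-3-[(tert-butyldimethylsilyloxy)methyl]furan-2(5H)-one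
Conditions: SO3·pyridine, DMSO, iPr2NEt, CH2Cl2, 0 °C to rt
Reagents that add atoms: none
Why: Parikh–Doering oxidation of the allylic alcohol converges both C8 epimers on one ketone and is compatible with the dithiane.

Step 20
Reactants: 28 the C8 ketone from step 19
Product: 29 4-[(1R,2R,3S)-2-(tert-butyldimethylsilyloxy)-3-[2-[(3S)-3-chloro-3-[(4R)-2,2-dimethyl-1,3-dioxolan-4-yl]butyl]-1,3-dithian-2-yl]-1-hydroxybutyl]-3-[(tert-butyldimethylsilyloxy)methyl]furan-2(5H)-one
Conditions: NaBH4, CeCl3·7H2O, MeOH/THF, −78 °C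
Reagents that add atoms: none
Why: Luche reduction is 1,2-selective for the ketone over lactone and conjugated alkene, and polar Felkin–Anh attack anti to the C9 silyloxy group should give the 8,9-syn (8R) alcohol.

Step 21
Reactants: 29 the (8R)-alcohol from step 20
Product: 30 4-[(1R,2R,3S)-2-(tert-butyldimethylsilyloxy)-3-[2-[(3S,4R)-3-chloro-4,5-dihydroxy-3-methylpentyl]-1,3-dithian-2-yl]-1-hydroxybutyl]-3-(hydroxymethyl)furan-2(5H)-one
Conditions: CSA (cat.), MeOH, 0 °C to rt
Reagents that add atoms: none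
Why: Acid-catalysed methanolysis removes the terminal acetonide and the primary allylic silyl ether together, while the hindered secondary C9 silyl ether, the tertiary chloride and the dithiane persist.

Step 22
Reactants: 30 the tetraol from step 21
Product: 31 (2S)-2-chloro-4-[2-[(2S,3R,4R)-3-(tert-butyldimethylsilyloxy)-4-hydroxy-4-[4-(hydroxymethyl)-5-oxo-2,5-dihydrofuran-3-yl]butan-2-yl]-1,3-dithian-2-yl]-2-methylbutanal
Conditions: NaIO4, THF/pH 7 buffer, 0 °C
Reagents that add atoms: none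
Why: Periodate glycol cleavage (Malaprade reaction) is much faster than sulfide oxidation, so one equivalent at 0 °C cuts only the 1,2-diol and gives the non-enolisable tertiary α-chloro aldehyde.

Step 23
Reactants: 31 the α-chloro aldehyde diol from step 22
Product: 33 (2S)-2-chloro-2-methyl-4-[2-[(2S,3R,4R)-3-(tert-butyldimethylsilyloxy)-4-(triethylsilyloxy)-4-[4-[(triethylsilyloxy)methyl]-5-(triisopropylsilyloxy)furan-3-yl]butan-2-yl]-1,3-dithian-2-yl]butanal, via bis-TES aldehyde 32 (not isolated)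
Conditions: TESOTf, 2,6-lutidine, CH2Cl2, −78 °C; then TIPSOTf, Et3N, −78 to −30 °C
Reagents that add atoms: triethylsilyl triflate CC[Si](CC)(CC)OS(=O)(=O)C(F)(F)F; triisopropylsilyl triflate CC(C)[Si](OS(=O)(=O)C(F)(F)F)(C(C)C)C(C)C
Why: Two-stage silylation: with 2,6-lutidine, too weak a base to enolise the lactone, TESOTf caps the C8 and C13 hydroxyls, then TIPSOTf with Et3N converts the butenolide into the aromatic 2-silyloxyfuran (soft enolisation), the bulky triflate and the low temperature sparing the hindered aldehyde, which has no α-hydrogen.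

Step 24
Reactants: 33 the silyloxyfuran α-chloro aldehyde from step 23
Product: 36 ten-membered epoxy butenolide with C1 dithiane (8-O-TES; 9-O-TBS; 13-O-TES; 4R,5R,6S,8R,9R,10S), via dienolate 34 (not isolated), via chlorohydrin alkoxide 35 (not isolated)
Conditions: TASF [(Me2N)3S+ Me3SiF2−], THF, −78 to −40 °C, slow addition of 33, about 1 mM
Reagents that add atoms: none
Why: Proposed new method: fluoride removes the furan silyl group and the dienolate, blocked at its α-carbon C11, attacks the aldehyde carbon C5 through C6 and restores the C7=C11 butenolide, after which the C5 alkoxide displaces the neighbouring tertiary chloride; the closest known reactions are the intermolecular fluoride- or Lewis acid-promoted vinylogous Mukaiyama aldol of 2-silyloxyfurans with α-chloro aldehydes and the closure of chlorohydrins to epoxides, here merged and run as a macrocyclisation. The ten-membered carbocycle closes by 10-exo-trig attack on the carbonyl, helped by the fully substituted dithiane carbon C1 and the flat furan, and the oxirane closes by 3-exo-tet displacement with inversion at C4, which also makes the aldol irreversible. C5 is set by Cornforth-type attack on the conformer with C=O anti to C–Cl, on the face next to the smaller methyl group, which after inversion at C4 gives the trans (4R,5R) epoxide. C6 is set by the macrocyclic transition state and is the uncertain element of the step. The step needs γ- rather than α-attack (secured by the C11 substituent), ring closure rather than oligomerisation (slow addition at high dilution onto a very electrophilic, non-enolisable aldehyde) and survival of the alkyl silyl ethers (the enol-type O–Si bond is by far the most fluoride-labile).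

Step 25
Reactants: 36 the macrocycle from step 24
Product: 37 macrocyclic 8,13-diol (C1 dithiane; 4,5-epoxide; 9-O-TBS)
Conditions: HF·pyridine, pyridine, THF, 0 °C
Reagents that add atoms: none
Why: Buffered HF·pyridine cleaves the two triethylsilyl ethers far faster than the hindered secondary TBS ether at C9 and is mild enough for the epoxide.

Step 26
Reactants: 37 the macrocyclic 8,13-diol
Product: 38 macrocyclic 13-acetate with free 8-OH (C1 dithiane; 9-O-TBS)
Conditions: AcCl, 2,4,6-collidine, CH2Cl2, −78 °C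
Reagents that add atoms: acetyl chloride CC(=O)Cl
Why: Acetyl chloride with collidine at −78 °C acetylates the primary allylic C13 alcohol selectively over the hindered secondary C8 alcohol.

Step 27
Reactants: 38 the 13-acetate
Product: 39 macrocyclic 13-acetate 8-methacrylate (C1 dithiane; 9-O-TBS)
Conditions: methacrylic anhydride, Et3N, DMAP (cat.), CH2Cl2, 0 °C to rt
Reagents that add atoms: methacrylic anhydride CC(=C)C(=O)OC(=O)C(C)=C
Why: DMAP-catalysed acylation (Steglich-type) of the remaining C8 hydroxyl installs the methacrylate under mild base.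

Step 28
Reactants: 39 the 8-methacrylate
Product: 40 C1 ketone with 9-O-TBS (otherwise the target)
Conditions: MeI, CaCO3, MeCN/H2O, 40 °C
Reagents that add atoms: water O
Why: Alkylative hydrolysis of the dithiane: S-methylation creates a sulfonium leaving group and water delivers the C1 carbonyl under CaCO3 buffering, which spares the epoxide, the esters and the C10 stereocentre.

Step 29
Reactants: 40 the 9-O-TBS ketone
Product: 41 CNP0185951.1 (target)
Conditions: HF·pyridine, pyridine, THF, 0 °C to rt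
Reagents that add atoms: none
Why: Buffered HF·pyridine desilylation frees the C9 hydroxyl under non-basic conditions, so that acyl migration from O8 to O9 and retro-aldol or epimerisation of the β-hydroxy ketone should not occur.

Compound list
1 | tert-butyl(but-3-yn-1-yloxy)dimethylsilane | C#CCCO[Si](C)(C)C(C)(C)C | starting material
2 | dimethyl[(1E)-4-(tert-butyldimethylsilyloxy)-2-methylbut-1-en-1-yl]alane | C[Al](C)/C=C(C)/CCO[Si](C)(C)C(C)(C)C | intermediate (not isolated)
3 | (E)-5-(tert-butyldimethylsilyloxy)-3-methylpent-2-en-1-ol | OC/C=C(C)/CCO[Si](C)(C)C(C)(C)C | intermediate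
4 | [(2R,3R)-3-[2-(tert-butyldimethylsilyloxy)ethyl]-3-methyloxiran-2-yl]methanol | OC[C@H]1O[C@]1(C)CCO[Si](C)(C)C(C)(C)C | intermediate
5 | (2R,3S)-5-(tert-butyldimethylsilyloxy)-3-chloro-3-methylpentane-1,2-diol | OC[C@@H](O)[C@@](C)(Cl)CCO[Si](C)(C)C(C)(C)C | intermediate
6 | (4R)-4-[(2S)-4-(tert-butyldimethylsilyloxy)-2-chlorobutan-2-yl]-2,2-dimethyl-1,3-dioxolane | CC1(C)OC[C@@H](O1)[C@@](C)(Cl)CCO[Si](C)(C)C(C)(C)C | intermediate
7 | (3S)-3-chloro-3-[(4R)-2,2-dimethyl-1,3-dioxolan-4-yl]butan-1-ol | CC1(C)OC[C@@H](O1)[C@@](C)(Cl)CCO | intermediate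
8 | (4R)-4-[(2S)-2-chloro-4-iodobutan-2-yl]-2,2-dimethyl-1,3-dioxolane | CC1(C)OC[C@@H](O1)[C@@](C)(Cl)CCI | intermediate
9 | (tert-butyldimethylsilyloxy)acetaldehyde | O=CCO[Si](C)(C)C(C)(C)C | starting material
10 | [(2R,3R)-1-(tert-butyldimethylsilyloxy)-3-methylpent-4-en-2-yl]oxy-diisopinocampheylborane (borinate ester) | C=C[C@@H](C)[C@H](CO[Si](C)(C)C(C)(C)C)OB([C@H]1C[C@H]2C[C@@H]([C@@H]1C)C2(C)C)[C@H]1C[C@H]2C[C@@H]([C@@H]1C)C2(C)C | intermediate (not isolated)
11 | (2R,3R)-1-(tert-butyldimethylsilyloxy)-3-methylpent-4-en-2-ol | C=C[C@@H](C)[C@@H](O)CO[Si](C)(C)C(C)(C)C | intermediate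
12 | (2R,3R)-1,2-bis(tert-butyldimethylsilyloxy)-3-methylpent-4-ene | C=C[C@@H](C)[C@@H](O[Si](C)(C)C(C)(C)C)CO[Si](C)(C)C(C)(C)C | intermediate
13 | 3-[(2S,3R)-3,4-bis(tert-butyldimethylsilyloxy)butan-2-yl]-1,2,4-trioxolane (secondary ozonide, mixture at the ring carbon) | C1OC(OO1)[C@@H](C)[C@@H](O[Si](C)(C)C(C)(C)C)CO[Si](C)(C)C(C)(C)C | intermediate (not isolated)
14 | (2S,3R)-3,4-bis(tert-butyldimethylsilyloxy)-2-methylbutanal | O=C[C@@H](C)[C@@H](O[Si](C)(C)C(C)(C)C)CO[Si](C)(C)C(C)(C)C | intermediate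
15 | propane-1,3-dithiol | SCCCS | starting material
16 | 2-[(2S,3R)-3,4-bis(tert-butyldimethylsilyloxy)butan-2-yl]-1,3-dithiane | S1CCCSC1[C@@H](C)[C@@H](O[Si](C)(C)C(C)(C)C)CO[Si](C)(C)C(C)(C)C | intermediate
17 | 2-lithio-2-[(2S,3R)-3,4-bis(tert-butyldimethylsilyloxy)butan-2-yl]-1,3-dithiane | [Li]C1(SCCCS1)[C@@H](C)[C@@H](O[Si](C)(C)C(C)(C)C)CO[Si](C)(C)C(C)(C)C | intermediate (not isolated)
18 | 2-[(2S,3R)-3,4-bis(tert-butyldimethylsilyloxy)butan-2-yl]-2-[(3S)-3-chloro-3-[(4R)-2,2-dimethyl-1,3-dioxolan-4-yl]butyl]-1,3-dithiane | CC1(C)OC[C@@H](O1)[C@@](C)(Cl)CCC1(SCCCS1)[C@@H](C)[C@@H](O[Si](C)(C)C(C)(C)C)CO[Si](C)(C)C(C)(C)C | intermediate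
19 | (2R,3S)-2-(tert-butyldimethylsilyloxy)-3-[2-[(3S)-3-chloro-3-[(4R)-2,2-dimethyl-1,3-dioxolan-4-yl]butyl]-1,3-dithian-2-yl]butan-1-ol | CC1(C)OC[C@@H](O1)[C@@](C)(Cl)CCC1(SCCCS1)[C@@H](C)[C@@H](O[Si](C)(C)C(C)(C)C)CO | intermediate
20 | (2R,3S)-2-(tert-butyldimethylsilyloxy)-3-[2-[(3S)-3-chloro-3-[(4R)-2,2-dimethyl-1,3-dioxolan-4-yl]butyl]-1,3-dithian-2-yl]butanal | CC1(C)OC[C@@H](O1)[C@@](C)(Cl)CCC1(SCCCS1)[C@@H](C)[C@@H](O[Si](C)(C)C(C)(C)C)C=O | intermediate
21 | but-2-yne-1,4-diol | OCC#CCO | starting material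
22 | 4-(tert-butyldimethylsilyloxy)but-2-yn-1-ol | OCC#CCO[Si](C)(C)C(C)(C)C | intermediate
23 | 4-(tert-butyldimethylsilyloxy)but-2-yn-1-yl methyl carbonate | COC(=O)OCC#CCO[Si](C)(C)C(C)(C)C | intermediate
24 | methyl 2-[(tert-butyldimethylsilyloxy)methyl]buta-2,3-dienoate | C=C=C(CO[Si](C)(C)C(C)(C)C)C(=O)OC | intermediate
25 | 3-[(tert-butyldimethylsilyloxy)methyl]-4-iodofuran-2(5H)-one | IC1=C(CO[Si](C)(C)C(C)(C)C)C(=O)OC1 | intermediate
26 | dichloro[4-[(tert-butyldimethylsilyloxy)methyl]-5-oxo-2,5-dihydrofuran-3-yl]chromium | Cl[Cr](Cl)C1=C(CO[Si](C)(C)C(C)(C)C)C(=O)OC1 | intermediate (not isolated)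
27 | C8 carbinol, both epimers: 4-[(2R,3S)-2-(TBSO)-3-[2-[(3S)-3-chloro-3-[(4R)-2,2-dimethyl-1,3-dioxolan-4-yl]butyl]-1,3-dithian-2-yl]-1-hydroxybutyl]-3-[(TBSO)methyl]furan-2(5H)-one | CC1(C)OC[C@@H](O1)[C@@](C)(Cl)CCC1(SCCCS1)[C@@H](C)[C@@H](O[Si](C)(C)C(C)(C)C)C(O)C1=C(CO[Si](C)(C)C(C)(C)C)C(=O)OC1 | intermediate
28 | C8 ketone: 4-[(2R,3S)-2-(TBSO)-3-[2-[(3S)-3-chloro-3-[(4R)-2,2-dimethyl-1,3-dioxolan-4-yl]butyl]-1,3-dithian-2-yl]butanoyl]-3-[(TBSO)methyl]furan-2(5H)-one | CC1(C)OC[C@@H](O1)[C@@](C)(Cl)CCC1(SCCCS1)[C@@H](C)[C@@H](O[Si](C)(C)C(C)(C)C)C(=O)C1=C(CO[Si](C)(C)C(C)(C)C)C(=O)OC1 | intermediate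
29 | (8R)-alcohol: 4-[(1R,2R,3S)-2-(TBSO)-3-[2-[(3S)-3-chloro-3-[(4R)-2,2-dimethyl-1,3-dioxolan-4-yl]butyl]-1,3-dithian-2-yl]-1-hydroxybutyl]-3-[(TBSO)methyl]furan-2(5H)-one | CC1(C)OC[C@@H](O1)[C@@](C)(Cl)CCC1(SCCCS1)[C@@H](C)[C@@H](O[Si](C)(C)C(C)(C)C)[C@H](O)C1=C(CO[Si](C)(C)C(C)(C)C)C(=O)OC1 | intermediate
30 | tetraol: 4-[(1R,2R,3S)-2-(TBSO)-3-[2-[(3S,4R)-3-chloro-4,5-dihydroxy-3-methylpentyl]-1,3-dithian-2-yl]-1-hydroxybutyl]-3-(hydroxymethyl)furan-2(5H)-one | OC[C@@H](O)[C@@](C)(Cl)CCC1(SCCCS1)[C@@H](C)[C@@H](O[Si](C)(C)C(C)(C)C)[C@H](O)C1=C(CO)C(=O)OC1 | intermediate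
31 | (2S)-2-chloro-4-[2-[(2S,3R,4R)-3-(TBSO)-4-hydroxy-4-[4-(hydroxymethyl)-5-oxo-2,5-dihydrofuran-3-yl]butan-2-yl]-1,3-dithian-2-yl]-2-methylbutanal | O=C[C@](Cl)(C)CCC1(SCCCS1)[C@@H](C)[C@@H](O[Si](C)(C)C(C)(C)C)[C@H](O)C1=C(CO)C(=O)OC1 | intermediate
32 | bis-TES aldehyde: as 31 with triethylsilyl ethers on the C8 and C13 oxygens | O=C[C@](Cl)(C)CCC1(SCCCS1)[C@@H](C)[C@@H](O[Si](C)(C)C(C)(C)C)[C@H](O[Si](CC)(CC)CC)C1=C(CO[Si](CC)(CC)CC)C(=O)OC1 | intermediate (not isolated)
33 | key-step precursor: (2S)-2-chloro-2-methyl-4-[2-[(2S,3R,4R)-3-(TBSO)-4-(TESO)-4-[4-[(TESO)methyl]-5-(TIPSO)furan-3-yl]butan-2-yl]-1,3-dithian-2-yl]butanal | O=C[C@](Cl)(C)CCC1(SCCCS1)[C@@H](C)[C@@H](O[Si](C)(C)C(C)(C)C)[C@H](O[Si](CC)(CC)CC)c1coc(O[Si](C(C)C)(C(C)C)C(C)C)c1CO[Si](CC)(CC)CC | intermediate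
34 | furan-2-olate (dienolate) of 33 after loss of the TIPS group | O=C[C@](Cl)(C)CCC1(SCCCS1)[C@@H](C)[C@@H](O[Si](C)(C)C(C)(C)C)[C@H](O[Si](CC)(CC)CC)c1coc([O-])c1CO[Si](CC)(CC)CC | intermediate (not isolated)
35 | ring-closed (4S,5R,6S)-4-chloro-5-alkoxide: ten-membered carbocycle with butenolide restored, before epoxide closure | C15(SCCCS5)CC[C@](C)(Cl)[C@H]([O-])[C@H]3OC(=O)C(CO[Si](CC)(CC)CC)=C3[C@@H](O[Si](CC)(CC)CC)[C@H](O[Si](C)(C)C(C)(C)C)[C@@H]1C | intermediate (not isolated)
36 | key-step product: (4R,5R,6S,8R,9R,10S) ten-membered carbocycle, C1 1,3-dithiane, 4,5-epoxide, 6,12-butenolide (C7=C11), 8-O-TES, 9-O-TBS, 13-O-TES | C15(SCCCS5)CC[C@@]2(C)O[C@@H]2[C@H]3OC(=O)C(CO[Si](CC)(CC)CC)=C3[C@@H](O[Si](CC)(CC)CC)[C@H](O[Si](C)(C)C(C)(C)C)[C@@H]1C | intermediate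
37 | as 36 with free 8-OH and 13-OH | C15(SCCCS5)CC[C@@]2(C)O[C@@H]2[C@H]3OC(=O)C(CO)=C3[C@@H](O)[C@H](O[Si](C)(C)C(C)(C)C)[C@@H]1C | intermediate
38 | as 37 with 13-O-acetyl | C15(SCCCS5)CC[C@@]2(C)O[C@@H]2[C@H]3OC(=O)C(COC(C)=O)=C3[C@@H](O)[C@H](O[Si](C)(C)C(C)(C)C)[C@@H]1C | intermediate
39 | as 38 with 8-O-methacryloyl | C15(SCCCS5)CC[C@@]2(C)O[C@@H]2[C@H]3OC(=O)C(COC(C)=O)=C3[C@@H](OC(=O)C(C)=C)[C@H](O[Si](C)(C)C(C)(C)C)[C@@H]1C | intermediate
40 | 9-O-TBS ether of the target (C1 ketone) | O=C1CC[C@@]2(C)O[C@@H]2[C@H]3OC(=O)C(COC(C)=O)=C3[C@@H](OC(=O)C(C)=C)[C@H](O[Si](C)(C)C(C)(C)C)[C@@H]1C | intermediate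
41 | CNP0185951.1: (4R,5R,6S,8R,9R,10S)-13-acetoxy-4,5-epoxy-9-hydroxy-8-methacryloyloxy-1-oxo ten-membered 6,12-butenolide | C=C(C)C(=O)O[C@@H]1C2=C(COC(C)=O)C(=O)O[C@@H]2[C@H]2O[C@]2(C)CCC(=O)[C@@H](C)[C@H]1O | target

Total step count: 29 (fragment A: steps 1–6; fragment B: steps 7–10; fragment C: steps 14–17).
Longest linear sequence: 21 steps, from 1 through steps 1–6, 11–13 and 18–29.

Steps most likely to fail

1. Step 24 (Proposed new method). The ten-membered closure may lose to intermolecular aldol addition or to simple protonation of the dienolate, and the macrocyclic transition state may deliver the wrong face at C6 or C5. The fallback uses known reactions and moves the ring closure to C7–C8. It sets out from 19: the C8 hydroxyl is protected with 4-methoxybenzyl trichloroacetimidate (cat. CSA) as the PMB ether F1; aqueous AcOH frees the diol F2 and NaIO4 gives the α-chloro aldehyde F3. Separately, iodobutenolide 25 is converted with TIPSOTf/Et3N into the 4-iodo-2-silyloxyfuran F4. An intermolecular BF3·OEt2-promoted vinylogous Mukaiyama aldol of F4 with F3 (Cornforth control at C5, the usual syn preference of silyloxyfurans at C6) gives the chlorohydrin F5, which Cs2CO3 in MeCN closes to the epoxide F6. DDQ in CH2Cl2/pH 7 buffer removes the PMB group to give the alcohol F7, Parikh–Doering oxidation gives the aldehyde F8, and an intramolecular Nozaki–Hiyama–Kishi reaction (CrCl2, NiCl2 cat., DMSO/THF, high dilution) closes the ring to the macrocyclic C8 alcohol F9; a wrong C8 epimer would be corrected by the oxidation/reduction pair of steps 19 and 20. HF·pyridine then removes the primary C13 silyl ether and the route is rejoined at 37.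

2. Step 23. While the silyl dienol ether is formed beside a free, very electrophilic aldehyde, the silyl triflate may trigger premature Mukaiyama addition between molecules, or the amine may eliminate HCl from the tertiary α-chloro aldehyde, so that 33 cannot be isolated clean. The fallback does not isolate the silyloxyfuran. It sets out from 31: excess TESOTf and iPr2NEt in CH2Cl2 at high dilution silylate both hydroxyls, form the silyloxyfuran in the flask and let it close onto the silyl-activated aldehyde (silylative vinylogous Mukaiyama aldol), giving the tris-TES chlorohydrin macrocycle F10. TBAF at 0 °C then cleaves the three TES ethers, the freed C5 alkoxide closes the epoxide, and the route is rejoined at 37.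

3. Step 20. Hydride delivery to the C8 ketone may show poor facial selectivity (chelation of cerium by the C9 oxygen would favour the 8S alcohol), and some conjugate reduction may compete. The fallback recycles the wrong epimer by inversion. It sets out from the 8S alcohol F11 separated after step 20: a Mitsunobu reaction with 4-nitrobenzoic acid (PPh3, DIAD) gives the inverted ester F12, and K2CO3 in MeOH at 0 °C releases 29, where the route is rejoined.

Further compounds
F1 | step 24 | PMB ether of 19 at the C8 oxygen | CC1(C)OC[C@@H](O1)[C@@](C)(Cl)CCC1(SCCCS1)[C@@H](C)[C@@H](O[Si](C)(C)C(C)(C)C)COCc1ccc(OC)cc1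
F2 | step 24 | 1,2-diol from F1 after acetonide removal | OC[C@@H](O)[C@@](C)(Cl)CCC1(SCCCS1)[C@@H](C)[C@@H](O[Si](C)(C)C(C)(C)C)COCc1ccc(OC)cc1
F3 | step 24 | α-chloro aldehyde with C8 O-PMB and C9 O-TBS | O=C[C@](Cl)(C)CCC1(SCCCS1)[C@@H](C)[C@@H](O[Si](C)(C)C(C)(C)C)COCc1ccc(OC)cc1
F4 | step 24 | 4-iodo-3-[(tert-butyldimethylsilyloxy)methyl]-2-(triisopropylsilyloxy)furan | Ic1coc(O[Si](C(C)C)(C(C)C)C(C)C)c1CO[Si](C)(C)C(C)(C)C
F5 | step 24 | open-chain (4S,5R,6R) chlorohydrin carrying the 4-iodobutenolide | COc1ccc(COC[C@H](O[Si](C)(C)C(C)(C)C)[C@H](C)C2(SCCCS2)CC[C@](C)(Cl)[C@H](O)[C@H]2OC(=O)C(CO[Si](C)(C)C(C)(C)C)=C2I)cc1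
F6 | step 24 | open-chain (4R,5R) epoxide carrying the 4-iodobutenolide, C8 O-PMB | COc1ccc(COC[C@H](O[Si](C)(C)C(C)(C)C)[C@H](C)C2(SCCCS2)CC[C@@]2(C)O[C@@H]2[C@H]2OC(=O)C(CO[Si](C)(C)C(C)(C)C)=C2I)cc1
F7 | step 24 | C8 primary alcohol from F6 | OC[C@H](O[Si](C)(C)C(C)(C)C)[C@H](C)C1(SCCCS1)CC[C@@]2(C)O[C@@H]2[C@H]3OC(=O)C(CO[Si](C)(C)C(C)(C)C)=C3I
F8 | step 24 | C8 aldehyde from F7 | O=C[C@H](O[Si](C)(C)C(C)(C)C)[C@H](C)C1(SCCCS1)CC[C@@]2(C)O[C@@H]2[C@H]3OC(=O)C(CO[Si](C)(C)C(C)(C)C)=C3I
F9 | step 24 | macrocyclic (8R)-alcohol with 9-O-TBS and 13-O-TBS | C15(SCCCS5)CC[C@@]2(C)O[C@@H]2[C@H]3OC(=O)C(CO[Si](C)(C)C(C)(C)C)=C3[C@@H](O)[C@H](O[Si](C)(C)C(C)(C)C)[C@@H]1C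
F10 | step 23 | macrocyclic chlorohydrin with TES ethers at O5, O8 and O13 and TBS at O9 | C15(SCCCS5)CC[C@](C)(Cl)[C@H](O[Si](CC)(CC)CC)[C@H]3OC(=O)C(CO[Si](CC)(CC)CC)=C3[C@@H](O[Si](CC)(CC)CC)[C@H](O[Si](C)(C)C(C)(C)C)[C@@H]1C
F11 | step 20 | (8S)-epimer of 29 | CC1(C)OC[C@@H](O1)[C@@](C)(Cl)CCC1(SCCCS1)[C@@H](C)[C@@H](O[Si](C)(C)C(C)(C)C)[C@@H](O)C1=C(CO[Si](C)(C)C(C)(C)C)C(=O)OC1
F12 | step 20 | (8R)-4-nitrobenzoate of 29 | CC1(C)OC[C@@H](O1)[C@@](C)(Cl)CCC1(SCCCS1)[C@@H](C)[C@@H](O[Si](C)(C)C(C)(C)C)[C@H](OC(=O)c2ccc(cc2)[N+](=O)[O-])C1=C(CO[Si](C)(C)C(C)(C)C)C(=O)OC1
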